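**Retrosynthetic overview**
1. Target 17 ⇐ ketone 14 by α-hydroxylation/acetylation at C2, the only enolisable site of the C3 ketone; 14 ⇐ alcohol 11 + isofraxidin 12 (Mitsunobu C11–O bond), then ketal removal.
2. 11 ⇐ hydroxy ketone 10 (methylenation of the C8 ketone); 10 ⇐ enone 7 by conjugate methylation at C10 and formaldehyde aldol at C9, both relayed from C5 (cis ring fusion).
3. 7 ⇐ Birch dienol ether 5 by amine-catalysed enantioselective proton transfer, which sets C5 (key step).
4. 5 ⇐ 6-methoxy-2-tetralone 1 (gem-dimethylation, ketalisation, Birch reduction).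
5. Ring order: ring A is the saturated ring of the tetralone, ring B is unveiled from the anisole ring, and the coumarin bicycle is attached intact late.

Assumption: atom labels are drimane-type (ring A = C1–C5 and C10, ring B = C5–C10, C11 = the OCH2 carbon on C9, β = face of the C10 methyl); the target SMILES is read as the cis-fused (2R,5S,9S,10S) isomer (5β-H, 9β-CH2OAr, 10β-CH3, 2α-OAc), and the pseudoenantiomer of the cinchona amine that gives the 5S enone is used in step 4.

**Step 1**
Reactants: 1 6-methoxy-3,4-dihydronaphthalen-2(1H)-one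
Product: 3 6-methoxy-1,1-dimethyl-3,4-dihydronaphthalen-2(1H)-one, via monomethyl ketone 2 (not isolated)
Conditions: NaH (2.3 equiv), MeI (2.5 equiv), THF, 0 °C → rt
Reagents that add atoms: iodomethane, CI
Why: The C1 position of a 2-tetralone is both benzylic and α to the ketone, so its sodium enolate undergoes two successive SN2 C-methylations (exhaustive enolate alkylation) and stops at the quaternary carbon, leaving no stereocentre in 3.

**Step 2**
Reactants: 3 6-methoxy-1,1-dimethyl-3,4-dihydronaphthalen-2(1H)-one
Product: 4 aryl ketal (ethylene ketal of 3)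
Conditions: HOCH2CH2OH, p-TsOH (cat.), PhMe, reflux, Dean–Stark
Reagents that add atoms: ethane-1,2-diol, OCCO
Why: Acid-catalysed ketalisation with azeotropic water removal masks the C3 ketone against the dissolving-metal and organometallic steps that follow, and no stereocentre is formed.

**Step 3**
Reactants: 4 aryl ketal
Product: 5 dienol ether (1-methoxy-1,4-diene with C8 enol ether and tetrasubstituted C5=C10 alkene)
Conditions: Li, NH3 (l), THF, t-BuOH, −78 → −33 °C; then MeOH
Reagents that add atoms: none
Why: Birch reduction of the anisole ring leaves the methoxy-bearing and the two alkyl-bearing carbons on the residual double bonds, giving an achiral dienol ether that carries the latent C8 carbonyl, while the ketal is inert to Li/NH3.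

**Step 4**
Reactants: 5 dienol ether
Product: 7 (5S)-enone (C8 ketone, C9=C10 alkene, 5β-H, C3 ketal), via β,γ-unsaturated ketone 6 (not isolated)
Conditions: 9-amino-9-deoxy-epi-quinine or 9-amino-9-deoxy-epi-quinidine (10 mol%, pseudoenantiomer as required for the 5S enone), CF3CO2H (20 mol%), H2O (3 equiv), PhMe, 25–40 °C
Reagents that add atoms: water, O
Why: Proposed new method: the primary ammonium salt of the cinchona diamine protonates the enol ether and exchanges methanol for the amine (or condenses with ketone 6 formed by concurrent hydrolysis) to give a β,γ-unsaturated iminium ion, whose catalyst-bound dienamine is reprotonated at C5 on one face by the neighbouring quinuclidinium before hydrolysis, so C5 is set by catalyst-controlled γ-protonation; the closest known reaction type is the cinchona primary-amine-catalysed enantioselective isomerisation of isolated β,γ-unsaturated cyclohexenones to γ-stereogenic cyclohex-2-enones (iminium–dienamine proton-transfer catalysis), extended here to direct use of a Birch dienol ether and to a γ-carbon flanked by a quaternary centre.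

**Step 5**
Reactants: 7 (5S)-enone
Product: 10 hydroxy ketone (C8 ketone, 9β-CH2OH, 10β-CH3, 5β-H), via lithium enolate 8 (not isolated), via lithium aldolate 9 (not isolated)
Conditions: Me2CuLi (from MeLi, CuI), Et2O, −78 → 0 °C; then CH2O (g), −78 °C; aq NH4Cl
Reagents that add atoms: lithium dimethylcuprate Me2CuLi, [Li+].C[Cu-]C; formaldehyde, C=O
Why: Conjugate addition of the Gilman cuprate occurs by axial attack at C10 anti to the pseudo-axial C4 branch (the trans mode would place the incoming methyl syn-axial to the C4β methyl), giving the cis-fused quaternary C10, and the regiospecific lithium enolate then undergoes an aldol reaction with monomeric formaldehyde at C9 by axial attack anti to the axial C1 bond, that is on the face of the new methyl, the other face being blocked by the axial C4 branch in the alternative chair.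

**Step 6**
Reactants: 10 hydroxy ketone
Product: 11 homoallylic alcohol (C8 exocyclic methylene, 9β-CH2OH)
Conditions: Zn, CH2Br2, TiCl4 (Lombardo reagent), THF/CH2Cl2, 0 °C → rt
Reagents that add atoms: dibromomethane, BrCBr
Why: Takai–Lombardo methylenation with the non-basic gem-dizinc/titanium reagent converts the hindered, enolisable β-hydroxy ketone into the exocyclic alkene without retro-aldol cleavage or epimerisation at C9, tolerates the free hydroxyl and the ketal, and touches no stereocentre.

**Step 7**
Reactants: 11 homoallylic alcohol, 12 isofraxidin (7-hydroxy-6,8-dimethoxy-2H-chromen-2-one)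
Product: 13 coumarin ether ketal
Conditions: PPh3, DIAD, THF, 0 → 50 °C
Reagents that add atoms: none
Why: Mitsunobu etherification couples the primary C11 alcohol with the acidic coumarin phenol (pKa about 8) by SN2 displacement at the activated CH2 carbon, so no stereocentre is involved.

**Step 8**
Reactants: 13 coumarin ether ketal
Product: 14 coumarin ether ketone (C3 ketone)
Conditions: 2 M HCl, THF, rt
Reagents that add atoms: water, O
Why: Mild aqueous acid hydrolyses the strained neopentyl dioxolane (acetal hydrolysis) to the C3 ketone while the aryl ether, the lactone and the 1,1-disubstituted alkene survive, and the stereocentres are untouched.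

**Step 9**
Reactants: 14 coumarin ether ketone
Product: 17 target CNP0183157.2, via potassium enolate 15 (not isolated), via potassium alkoxide 16 (not isolated)
Conditions: KN(SiMe3)2, THF, −78 °C; (±)-trans-3-phenyl-2-(phenylsulfonyl)oxaziridine, −78 °C; then Ac2O, DMAP, −78 → 0 °C
Reagents that add atoms: (±)-trans-3-phenyl-2-(phenylsulfonyl)oxaziridine, O=S(=O)(c1ccccc1)N1OC1c1ccccc1; acetic anhydride, CC(=O)OC(C)=O
Why: The ketone can enolise only toward C2, the potassium enolate is oxidised by the N-sulfonyloxaziridine (Davis α-hydroxylation) from the α face, away from the syn-axial C10 and C4β methyl groups as in electrophilic substitution of 4,4-dimethyl-3-oxo terpenoids, and in situ O-acetylation of the alkoxide gives the equatorial 2α-acetate (2R).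

**Compound list**
1 | 6-methoxy-3,4-dihydronaphthalen-2(1H)-one (6-methoxy-2-tetralone) | COc1ccc2c(c1)CCC(=O)C2 | starting material
2 | 6-methoxy-1-methyl-3,4-dihydronaphthalen-2(1H)-one (racemic, transient, not isolated) | COc1ccc2c(c1)CCC(=O)C2C | intermediate
3 | 6-methoxy-1,1-dimethyl-3,4-dihydronaphthalen-2(1H)-one | COc1ccc2c(c1)CCC(=O)C2(C)C | intermediate
4 | 6'-methoxy-1',1'-dimethyl-3',4'-dihydro-1'H-spiro[[1,3]dioxolane-2,2'-naphthalene] | COc1ccc2c(c1)CCC1(OCCO1)C2(C)C | intermediate
5 | 6'-methoxy-1',1'-dimethyl-3',4',5',8'-tetrahydro-1'H-spiro[[1,3]dioxolane-2,2'-naphthalene] (achiral dienol ether) | COC1=CCC2=C(C1)CCC1(OCCO1)C2(C)C | intermediate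
6 | 5,5-dimethyl-6,6-(ethylenedioxy)-3,4,5,6,7,8-hexahydronaphthalen-2(1H)-one (C8 ketone, C5=C10 alkene, achiral, not isolated) | O=C1CCC2=C(C1)CCC1(OCCO1)C2(C)C | intermediate
7 | (4aS)-5,5-dimethyl-6,6-(ethylenedioxy)-4,4a,5,6,7,8-hexahydronaphthalen-2(3H)-one (C8 ketone, C9=C10 alkene, 5β-H, 5S) | O=C1CC[C@H]2C(=C1)CCC1(OCCO1)C2(C)C | intermediate
8 | lithium enolate C8(OLi)=C9 of the cis-fused decalin, 10β-CH3, 5β-H, C3 ethylene ketal, (5S,10S) (not isolated) | [Li+].[O-]C1=C[C@@]2(C)CCC3(OCCO3)C(C)(C)[C@H]2CC1 | intermediate
9 | lithium alkoxide of 10 (C11–OLi), (5S,9S,10S) (not isolated) | O=C1CC[C@@H]2C(C)(C)C3(OCCO3)CC[C@]2(C)[C@H]1C[O-].[Li+] | intermediate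
10 | cis-fused hydroxy ketone: C8 ketone, 9β-CH2OH, 10β-CH3, 5β-H, C4 gem-dimethyl, C3 ethylene ketal, (5S,9S,10S) | O=C1CC[C@@H]2C(C)(C)C3(OCCO3)CC[C@]2(C)[C@H]1CO | intermediate
11 | cis-fused homoallylic alcohol: C8 exocyclic methylene, 9β-CH2OH, 10β-CH3, 5β-H, C3 ethylene ketal, (5S,9S,10S) | C=C1CC[C@@H]2C(C)(C)C3(OCCO3)CC[C@]2(C)[C@H]1CO | intermediate
12 | isofraxidin (7-hydroxy-6,8-dimethoxy-2H-chromen-2-one) | COc1cc2ccc(=O)oc2c(OC)c1O | starting material
13 | 7-O-ether of isofraxidin with alcohol 11 (C11–O–C7 of the coumarin), C3 ethylene ketal, (5S,9S,10S) | C=C1CC[C@@H]2C(C)(C)C3(OCCO3)CC[C@]2(C)[C@H]1COc1c(OC)cc2ccc(=O)oc2c1OC | intermediate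
14 | 3-ketone of 13: C3 ketone, C8 exocyclic methylene, 9β-CH2O-coumarin, 10β-CH3, 5β-H, (5S,9S,10S) | C=C1CC[C@@H]2C(C)(C)C(=O)CC[C@]2(C)[C@H]1COc1c(OC)cc2ccc(=O)oc2c1OC | intermediate
15 | potassium enolate C3(OK)=C2 of 14, (5S,9S,10S) (not isolated) | C=C1CC[C@@H]2C(C)(C)C([O-])=CC[C@]2(C)[C@H]1COc1c(OC)cc2ccc(=O)oc2c1OC.[K+] | intermediate
16 | potassium 2α-alkoxide of the 2-hydroxy-3-ketone, (2R,5S,9S,10S) (not isolated) | C=C1CC[C@@H]2C(C)(C)C(=O)[C@H]([O-])C[C@]2(C)[C@H]1COc1c(OC)cc2ccc(=O)oc2c1OC.[K+] | intermediate
17 | CNP0183157.2: 2α-acetoxy-3-oxo cis-fused drimane-type 7-O-ether of isofraxidin, (2R,5S,9S,10S) | C=C1CC[C@@H]2C(C)(C)C(=O)[C@H](OC(C)=O)C[C@]2(C)[C@H]1COc1c(OC)cc2ccc(=O)oc2c1OC | target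

**Summary**
Total step count: 9. Longest linear sequence: 9 steps (1 → 17); isofraxidin 12 is bought and used as such.

**Steps most likely to fail**

Step 4 (proposed new step). The γ-protonation next to the quaternary C4 may be slow or poorly selective, and direct aminolysis of the enol ether is untested. The fallback sets out from 5 and separates the two events with known chemistry. Oxalic acid in aqueous THF/MeOH at 0 °C hydrolyses 5 to the β,γ-unsaturated ketone 6, which is isolated; this makes no compound outside the list (F0). Ketone 6 is then isomerised in a separate operation by the established cinchona primary amine/carboxylic acid protocol for isolated β,γ-unsaturated cyclohexenones, and the route is rejoined at 7. This removes the untested aminolysis but not the hindrance at C5.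

Step 5. The cuprate may add sluggishly to the hindered β,β-disubstituted enone, capture of the lithium enolate by gaseous formaldehyde may be incomplete, or the C9 face selectivity may be eroded. The fallback sets out from 7. Me2CuLi in the presence of Me3SiCl gives the isolable trimethylsilyl enol ether F1. F1 is then hydroxymethylated in a Lewis-acid Mukaiyama aldol with aqueous formaldehyde and Yb(OTf)3 in THF/H2O, rejoining the route at 10.

Step 7. The alcohol is β-branched and next to a quaternary centre, and the phenol carries two ortho methoxy groups, so the Mitsunobu reaction may stall or give elimination toward the diene. The fallback sets out from 11. MsCl/Et3N in CH2Cl2 gives the methanesulfonate F2, which is displaced by isofraxidin 12 with Cs2CO3 in DMF at 80 °C (Williamson-type SN2), rejoining the route at 13.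

**Further compounds**
F0 | step 4 | none | none
F1 | step 5 | trimethylsilyl enol ether C8(OSiMe3)=C9 of the cis-fused decalin, 10β-CH3, 5β-H, C3 ethylene ketal, (5S,10S) | C[Si](C)(C)OC1=C[C@@]2(C)CCC3(OCCO3)C(C)(C)[C@H]2CC1
F2 | step 7 | methanesulfonate of alcohol 11 (C11–OSO2CH3), (5S,9S,10S) | C=C1CC[C@@H]2C(C)(C)C3(OCCO3)CC[C@]2(C)[C@H]1COS(C)(=O)=O
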